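The trap in this flask is to take the peak of target for its yield: in the winter run target reads 65.3% at 1.33 min, yet 25.0% at 4.00 min. So I follow how long target has been standing in the flask.

common to all: added ligand 2.7 µM
- winter: starting material 17 mM; second substrate 17 mM; protic impurity 0.85 mM; enzyme 3.2 µM; run made earlier
- spring: starting material 17 mM; second substrate 17 mM; protic impurity 0.85 mM; enzyme 1.6 µM; run made earlier
- south-west: starting material 17 mM; second substrate 17.0 mM; protic impurity 0.850 mM; enzyme 3.2 µM; everything together at the start; time 4.0 min
- west: starting material 17 mM; second substrate 17.0 mM (fed, over 2.5 min); protic impurity 0.850 mM; enzyme 3.2 µM; all else is in the flask from the start; the feed brings no volume worth counting; time 4.0 min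
- north-east: starting material 17 mM (fed, over 2.5 min); second substrate 17.0 mM; protic impurity 0.850 mM; enzyme 3.2 µM; all else is in the flask from the start; the feed brings no volume worth counting; time 4.0 min
- south-east: starting material 17 mM; second substrate 17.0 mM (fed, over 40 s); protic impurity 0.850 mM; enzyme 3.2 µM; all else is in the flask from the start; the feed brings no volume worth counting; time 4.0 min
- south: starting material 17 mM; second substrate 17.0 mM (in portions, 5, over 2.5 min); protic impurity 0.850 mM; enzyme 3.2 µM; first portion at the start, last at 2.5 min; time 4.0 min

- winter (time / min: target / %, starting material / %): 0.333: 39.2, 59.6; 0.500: 51.5, 44.2; 0.833: 64.4, 22.3; 1.33: 65.3, 7.7; 2.50: 43.8, 1.1; 4.00: 25.0, 0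
- spring (time / s: target / %, starting material / %): 10.0: 11.0, 88.5; 12.0: 13.9, 86.0; 20.0: 21.2, 77.7; 25.0: 25.9, 72.7

(readings scatter by 0.3 percentage points)

- the flask that comes out highest in amount of target, in percent of the starting material charged, or "all alike" when all lie within 1.5 percentage points (south-west / west / north-east / south-east / south / all alike)
- target at the end, in percent of the starting material charged, south-west
- target at the end, in percent of the starting material charged, west
- target at the end, in percent of the starting material charged, north-east
- target at the end, in percent of the starting material charged, south-east
- target at the end, in percent of the starting material charged, south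

I reckon with rates. At the start of the winter run starting material goes with a first-order constant of 1.55 min⁻¹, and between 0.333 min and 0.833 min with 1.97 min⁻¹. A partner used up alongside it would lower that constant, but the constant rises, so I take second substrate as no brake and freeze the constant. The spring run, with half the enzyme, gives 0.765 min⁻¹, half the winter start, so the constant follows the enzyme, and the asked flasks hold the winter charge of it. I therefore expect south-west, west, south-east and south all near the winter end value, 25.0%.

The quantity I carry is the fading constant, the pseudo-first-order constant with which target is lost once its formation has nearly stopped. From 2.50 min, with starting material at 1.1%, the winter tail gives 0.374 min⁻¹, slower than formation.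

I take formation as first order, and so I reckon a portion of starting material fed later as a winter flask started later. A steady feed over 2.5 min delays the mean portion by 1.25 min. The last portion is 1.50 min old at the end, past the time of the highest winter reading, so I put each portion on the tail. In my reckoning the winter end value is then multiplied by exp(fading constant × delay), 1.60, and I commit to 40.0% for north-east.

The forecast, holding that “the end value depends on how late target is formed”, gives 25% for south-west, 35% for west, 43% for north-east, 26% for south-east and 36% for south, with north-east highest; for west and south it stands above my value.

The flasks give 24.8% for south-west, 24.8% for west, 24.9% for south-east, 24.7% for south and 40.1% for north-east, the highest.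

    target + enzyme ⇌ isomer of the product + enzyme, rate k1*[enzyme]*[target] forward; the back reaction follows from the equilibrium constant (K = 11.0, k = 3400 L mol⁻¹ s⁻¹)
    starting material + enzyme ⇌ complex A (K = 70.0 L mol⁻¹, k = 79000 L mol⁻¹ s⁻¹)
    second substrate + enzyme ⇌ complex B (K = 26.0 L mol⁻¹, k = 97000 L mol⁻¹ s⁻¹)
    second substrate + protic impurity → quenched substrate (k = 4.20 L mol⁻¹ s⁻¹)
    enzyme + added ligand ⇌ idle complex (K = 4.00 × 10⁵ L mol⁻¹, k = 1100 L mol⁻¹ s⁻¹)
    complex A → enzyme + target (k = 320 s⁻¹)
    complex B → enzyme + second product (k = 240 s⁻¹)

In south-west isomer of the product stands at 75.2% at the end. In north-east it stands at 59.3% at the end, less than in south-west. I use the fading constant once more on north-east dosed over 0.750 min: the delay is 0.375 min, the multiplier 1.15, and from south-west I reckon 28.5%. That run gives 28.0%.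

Readings and results are calculated on assumed constants; scatter was added.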